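**Retrosynthetic overview**

- Feature: in the fully substituted benzene ring (C1–OH, C2–OH, C3–Br, C4–Br, C5–CH3, C6–Br), C3 is a bromine-bearing carbon between the oxygenated C2 and C4. Taking it out leaves C1, C2, C4, C5, C6 as a mirror-symmetric five-membered 1,2-dioxygenated ring with the methyl opposite the C1–C2 bond.
- Last disconnection: C4–Br and C6–Br, by twofold electrophilic bromination of 3-bromo-5-methylbenzene-1,2-diol.
- Key disconnection: C2–C3 and C3–C4, by dibromocarbene addition and cyclopropane opening on 5-methyl-2,3-bis(tert-butyldimethylsilyloxy)cyclopenta-1,3-diene, with bromoform supplying the C3–Br unit.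
- The diene comes from 4-methylcyclopentane-1,2-dione by double O-silylation; the dione comes from diethyl oxalate and diethyl 3-methylglutarate by double Claisen condensation and decarboxylation.
- Ring order: the five-membered carbocycle is made first (step 1) and is expanded to the six-membered aromatic ring in step 4.

Key step: step 4

Remark: compounds 3 and 4 are drawn as keto forms although both should exist largely as enols; this does not change the chemistry. TBS = tert-butyldimethylsilyl.

**Step 1**
Reactants: 1 diethyl oxalate; 2 diethyl 3-methylglutarate
Product: 3 diethyl 2-methyl-4,5-dioxocyclopentane-1,3-dicarboxylate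
Conditions: NaOEt (2.2 equiv), EtOH, 0 °C → reflux; then cold 2 M HCl
Reagents that add atoms: none
Why: Double crossed Claisen condensation (the second one a Dieckmann-type 5-exo-trig closure) of the two α-CH2 groups of 2 on non-enolisable 1 should be driven to completion by double deprotonation of the product, as with the parent glutarate.

**Step 2**
Reactants: 3 diethyl 2-methyl-4,5-dioxocyclopentane-1,3-dicarboxylate
Product: 4 4-methylcyclopentane-1,2-dione
Conditions: 20% aq. H2SO4, reflux; extraction with CH2Cl2
Reagents that add atoms: none
Why: Acid hydrolysis of both β-keto esters followed by decarboxylation of the β-keto acids should leave the 1,2-dione, which erases both ester-bearing stereocentres and gives a compound with a mirror plane through C4.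

**Step 3**
Reactants: 4 4-methylcyclopentane-1,2-dione
Product: 5 5-methyl-2,3-bis(tert-butyldimethylsilyloxy)cyclopenta-1,3-diene
Conditions: TBSOTf (2.3 equiv), Et3N (3.5 equiv), CH2Cl2, −78 → 0 °C; cold pentane/aq. NaHCO3 work-up; used crude, kept below 0 °C
Reagents that add atoms: tert-butyldimethylsilyl trifluoromethanesulfonate, CC(C)(C)[Si](C)(C)OS(=O)(=O)C(F)(F)F
Why: Soft enolisation should silylate the enol OH first and then, after silyl triflate activation of the remaining enone carbonyl, remove a proton from the α′ CH2 and not the γ CH(CH3), giving the cross-conjugated 2-silyloxy-1,3-diene as is usual for cyclic enones; the bulky TBS groups and the cold work-up are meant to hold back 1,5-hydrogen shift and dimerisation.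

**Step 4**
Reactants: 5 5-methyl-2,3-bis(tert-butyldimethylsilyloxy)cyclopenta-1,3-diene; 6 bromoform
Product: 9 3-bromo-5-methylbenzene-1,2-diol, via dibromocyclopropane 7 (not isolated), via bis-silyl bromoarene 8 (not isolated)
Conditions: CHBr3 (1.1 equiv), KOtBu (2.3 equiv, in portions), pentane, −30 → 0 °C; aq. NH4Cl work-up; crude, KHF2 (3 equiv), MeOH, rt
Reagents that add atoms: none
Why: tert-Butoxide removes HBr from bromoform by α-elimination and the electrophilic singlet dibromocarbene adds in a concerted [2+1] manner to one electron-rich silyl enol ether double bond of 5, giving 7. The dibromocyclopropane, fused to a five-membered ring and carrying a silyloxy donor on a fusion carbon, then undergoes disrotatory two-electron electrocyclic opening with departure of the endo bromide; the shared ring-fusion bond breaks, so the six-membered ring is closed by one-carbon expansion (not by cyclisation) with the carbene carbon becoming C3, bonded to C2 and C4. The silyloxy-stabilised allyl cation loses the proton of the neighbouring CH(CH3) carbon (or a silyl group followed by dienone–phenol tautomerisation), a second equivalent of base takes up the HBr, and the gain of aromaticity makes the sequence irreversible. The closest known reaction types are the dihalocarbene ring expansion of cyclic silyl enol ethers to 2-halo-enones and of cyclopentadienes and indenes to halobenzenes and 2-halonaphthalenes. No stereocentre survives; site selectivity is not needed because the mirror plane through the CH(CH3) carbon makes the two enol ether double bonds equivalent and the two oxygenated carbons are joined only by a single bond, and mono-addition is secured by about one equivalent of bromoform, by fast aromatisation to an arene that the carbene does not attack, and by adding the base in portions to the bromoform-containing solution so that bromoform, which is deprotonated faster, consumes the base before the doubly allylic C–H does. KHF2 in methanol then cleaves both aryl silyl ethers and funnels any partly desilylated material to 9.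

**Step 5**
Reactants: 9 3-bromo-5-methylbenzene-1,2-diol
Product: 10 3,4,6-tribromo-5-methylbenzene-1,2-diol
Conditions: Br2 (2.1 equiv), AcOH, 10 °C → rt; aq. Na2S2O4 work-up
Reagents that add atoms: bromine, BrBr
Why: Electrophilic aromatic bromination should take place at C4 (para to the C1 hydroxyl) and C6 (ortho to it), the only unsubstituted ring positions and both activated by hydroxyl and methyl, while the dithionite work-up returns any o-quinone formed by over-oxidation to the catechol.

**Compound list**

1 | diethyl oxalate | CCOC(=O)C(=O)OCC | starting material
2 | diethyl 3-methylglutarate (diethyl 3-methylpentanedioate) | CCOC(=O)CC(C)CC(=O)OCC | starting material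
3 | diethyl 2-methyl-4,5-dioxocyclopentane-1,3-dicarboxylate (mixture of stereoisomers and enol forms; both stereocentres are erased in step 2) | CCOC(=O)C1C(C)C(C(=O)OCC)C(=O)C1=O | intermediate
4 | 4-methylcyclopentane-1,2-dione (achiral diketo form; enol form 2-hydroxy-4-methylcyclopent-2-en-1-one) | CC1CC(=O)C(=O)C1 | intermediate
5 | 5-methyl-2,3-bis(tert-butyldimethylsilyloxy)cyclopenta-1,3-diene (achiral) | CC1C=C(O[Si](C)(C)C(C)(C)C)C(O[Si](C)(C)C(C)(C)C)=C1 | intermediate
6 | bromoform | BrC(Br)Br | starting material
7 | 6,6-dibromo-1,2-bis(tert-butyldimethylsilyloxy)-4-methylbicyclo[3.1.0]hex-2-ene (racemic, cis ring fusion, cyclopropane expected anti to the methyl; configuration lost on ring opening) | CC1C=C(O[Si](C)(C)C(C)(C)C)C2(O[Si](C)(C)C(C)(C)C)C1C2(Br)Br | intermediate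
8 | 1-bromo-2,3-bis(tert-butyldimethylsilyloxy)-5-methylbenzene | Cc1cc(Br)c(O[Si](C)(C)C(C)(C)C)c(O[Si](C)(C)C(C)(C)C)c1 | intermediate
9 | 3-bromo-5-methylbenzene-1,2-diol | Cc1cc(O)c(O)c(Br)c1 | intermediate
10 | 3,4,6-tribromo-5-methylbenzene-1,2-diol | Cc1c(Br)c(O)c(O)c(Br)c1Br | target

**Totals**

Total step count: 5. Longest linear sequence: 5 steps (from 1 and 2 to 10).

**Steps most likely to fail**

Step 4. tert-Butoxide may deprotonate the doubly allylic CH(CH3) position and scramble the diene through the cyclopentadienide, the base may strip silyl groups before the carbene adds, or a second carbene may add before the ring opens. Carbon insertion on the methyl side after such scrambling would be tolerated, because the last step brominates every remaining ring position, but insertion between the two oxygenated carbons would not.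

The fallback avoids the cyclopentadiene and performs the same one-carbon insertion on a saturated ketone. It sets out from 4 and returns at 9:
- Compound 4 is mono-ketalised (ethylene glycol, 1 equiv, TsOH cat., toluene, Dean–Stark) to 8-methyl-1,4-dioxaspiro[4.4]nonan-6-one F1; the symmetry of 4 allows only one monoketal.
- Deprotonation at the only α-CH2 (LDA, THF, −78 °C; TBSCl, DMPU) should give tert-butyldimethyl[(8-methyl-1,4-dioxaspiro[4.4]non-6-en-6-yl)oxy]silane F2.
- Dibromocarbene (CHBr3, KOtBu, pentane, −20 °C → rt) should add to the enol ether to give 6,6-dibromo-1-(tert-butyldimethylsilyloxy)-4-methylspiro[bicyclo[3.1.0]hexane-2,2'-[1,3]dioxolane] F3.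
- F3 should open in the flask with loss of bromide and the silyl group, the established route from silyl enol ethers to 2-bromo-enones, giving 7-bromo-9-methyl-1,4-dioxaspiro[4.5]dec-7-en-6-one F4.
- Aqueous HCl in THF then removes the ketal; the liberated 3-bromo-5-methylcyclohex-3-ene-1,2-dione F5 is a tautomer of 9 and should aromatise at once.

Step 3. Deprotonation may occur at the γ CH(CH3) position, the ammonium salt may equilibrate the product to the conjugated enediol isomer, and 1,5-hydrogen shift or Diels–Alder dimerisation may set in on warming or concentration.

The fallback stages the silylation so that the second enolisation is an irreversible kinetic deprotonation of a purified enone in the absence of ammonium salts. It sets out from 4 and returns at 5: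
- TBSCl and imidazole in DMF at rt should silylate only the enol oxygen, giving 2-(tert-butyldimethylsilyloxy)-4-methylcyclopent-2-en-1-one F6, which can be purified and stored.
- LDA in THF at −78 °C removes an α′ proton, and trapping with TBSOTf at −78 °C followed by a cold non-aqueous work-up (pentane, filtration) should deliver 5.

Step 5. Bromine may oxidise the electron-rich catechol to the o-quinone and on to addition or ring-degradation products, or substitution may stall after the first bromine enters the crowded ring.

The fallback brominates a protected catechol. It sets out from 9 and returns at 10: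
- MeI and K2CO3 in acetone at reflux give 1-bromo-2,3-dimethoxy-5-methylbenzene F7.
- Br2 (2.2 equiv) in AcOH at 50 °C should brominate both remaining positions to give 1,2,4-tribromo-5,6-dimethoxy-3-methylbenzene F8.
- BBr3 in CH2Cl2 (−78 °C → rt) cleaves both methyl ethers to give 10.

**Further compounds**

F1 | step 4 | 8-methyl-1,4-dioxaspiro[4.4]nonan-6-one | CC1CC(=O)C2(C1)OCCO2
F2 | step 4 | tert-butyldimethyl[(8-methyl-1,4-dioxaspiro[4.4]non-6-en-6-yl)oxy]silane | CC1C=C(O[Si](C)(C)C(C)(C)C)C2(C1)OCCO2
F3 | step 4 | 6,6-dibromo-1-(tert-butyldimethylsilyloxy)-4-methylspiro[bicyclo[3.1.0]hexane-2,2'-[1,3]dioxolane] | CC1CC2(OCCO2)C3(O[Si](C)(C)C(C)(C)C)C1C3(Br)Br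
F4 | step 4 | 7-bromo-9-methyl-1,4-dioxaspiro[4.5]dec-7-en-6-one | CC1CC2(OCCO2)C(=O)C(Br)=C1
F5 | step 4 | 3-bromo-5-methylcyclohex-3-ene-1,2-dione | CC1CC(=O)C(=O)C(Br)=C1
F6 | step 3 | 2-(tert-butyldimethylsilyloxy)-4-methylcyclopent-2-en-1-one | CC1CC(=O)C(O[Si](C)(C)C(C)(C)C)=C1
F7 | step 5 | 1-bromo-2,3-dimethoxy-5-methylbenzene | COc1cc(C)cc(Br)c1OC
F8 | step 5 | 1,2,4-tribromo-5,6-dimethoxy-3-methylbenzene | COc1c(Br)c(C)c(Br)c(Br)c1OC
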